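Ring B (the carbocycle, isochromene numbering) is cut across two opposite bonds, C4a–C8a and C6–C7, into two three-carbon units: an ynal (C6 aldehyde, C4a as its β-carbon) and an acetoacetate bearing a CH2CHO arm (C8a α to aldehyde C1, C7 the ketone). One pot joins them: the morpholine enamine of the aldehyde adds to the ynal (C8a–C4a), then a chiral triazolylidene unites the two carbonyl carbons C6 and C7 of like polarity by a crossed benzoin, closing ring B and setting C7 and C8. The feature exploited is the 1,3-relation of carbonyl-derived C6 to acceptor C4a and of ketone C7 to donor C8a. Ring A follows by alkyne cycloisomerization.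

Key step: step 7

The enantiomer of the aminoindanol triazolium salt is chosen so that it delivers 7R; both mirror images are commercial.

Step 1
Reactants: 1 (S)-1-bromo-2-methylbutane; 2 N-methoxy-N-methylacetamide
Product: 4 (S)-4-methylhexan-2-one, via Grignard reagent 3 (not isolated)
Conditions: Mg, THF, reflux; then 2, 0 °C → rt; 1 M HCl
Reagents that add atoms: none
Why: Weinreb ketone synthesis, in which the primary Grignard reagent adds only once because the magnesium-chelated tetrahedral adduct survives until the acidic quench; the β-stereocentre is not touched.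

Step 2
Reactants: 4 (S)-4-methylhexan-2-one
Product: 5 (2S,4S)-4-methylhexan-2-ol
Conditions: alcohol dehydrogenase of Prelog selectivity (ketoreductase class), NAD+ (cat.), i-PrOH (10 vol %), phosphate buffer pH 7.5, 30 °C
Reagents that add atoms: none
Why: Enzymatic ketone reduction, in which a Prelog-selective ketoreductase delivers hydride to the Re face of a methyl ketone and so should set C2 as S regardless of the remote C4 centre; isopropanol recycles the cofactor.

Step 3
Reactants: 5 (2S,4S)-4-methylhexan-2-ol; 6 ethyl 2-acetylpent-4-enoate (1.5 equiv)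
Product: 7 (2S,4S)-4-methylhexan-2-yl 2-acetylpent-4-enoate (both C2 epimers)
Conditions: DMAP (0.3 equiv), toluene, reflux, 4 Å MS (removal of EtOH)
Reagents that add atoms: none
Why: DMAP-catalysed transesterification of an α-monosubstituted β-keto ester with a secondary alcohol, driven by removal of ethanol; acyl–oxygen cleavage leaves the carbinol configuration intact.

Step 4
Reactants: 7 (2S,4S)-4-methylhexan-2-yl 2-acetylpent-4-enoate
Product: 9 (2S,4S)-4-methylhexan-2-yl 2-acetyl-4-oxobutanoate, via ozonide 8 (not isolated)
Conditions: O3, CH2Cl2, −78 °C; then PPh3, −78 °C → rt; used crude at once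
Reagents that add atoms: ozone [O-][O+]=O
Why: Ozonolysis with reductive work-up cleaves the terminal alkene much faster than the hydrogen-bonded keto ester enol; the keto aldehyde is kept free of acid because acid would cyclize it to a furan.

Step 5
Reactants: 10 hexa-2,4-diyne-1,6-diol (3 equiv); 11 tert-butyl (triphenylphosphoranylidene)acetate (1 equiv)
Product: 13 tert-butyl (E)-8-hydroxyoct-2-en-4,6-diynoate, via hydroxy ynal 12 (not isolated)
Conditions: activated MnO2, CH2Cl2/THF, rt; filtration, chromatography (excess diol recovered)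
Reagents that add atoms: none
Why: Tandem oxidation–Wittig olefination, in which MnO2 oxidizes one propargylic alcohol to the unstable ynal and the stabilized ylide traps it in situ as the E-enoate; the excess of the symmetric diol should limit double reaction.

Step 6
Reactants: 13 tert-butyl (E)-8-hydroxyoct-2-en-4,6-diynoate
Product: 14 tert-butyl (E)-8-oxooct-2-en-4,6-diynoate
Conditions: activated MnO2, CH2Cl2, rt; filtered and used directly
Reagents that add atoms: none
Why: MnO2 oxidation of a propargylic alcohol stops at the conjugated ynal and leaves the enoate and the diyne untouched.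

Step 7
Reactants: 9 (2S,4S)-4-methylhexan-2-yl 2-acetyl-4-oxobutanoate (1.1 equiv); 14 tert-butyl (E)-8-oxooct-2-en-4,6-diynoate
Product: 17 ring B ketol (2S,4S)-4-methylhexan-2-yl (1R,6R)-6-hydroxy-6-methyl-2-(morpholin-4-ylmethylidene)-5-oxo-3-[(3E)-5-tert-butoxy-5-oxopent-3-en-1-yn-1-yl]cyclohex-3-ene-1-carboxylate, via enamine 15 (not isolated), via aminodienal 16 (not isolated)
Conditions: morpholine (1.0 equiv), 4 Å MS, CH2Cl2, 0 °C; then 14, t-BuOH co-solvent, −40 °C → rt; then cis-2-mesityl-5a,10b-dihydro-4H,6H-indeno[2,1-b][1,2,4]triazolo[4,3-d][1,4]oxazinium chloride (15 mol %, enantiomer selected for 7R), DBU (20 mol %), 35 °C; one flask, no work-up between the additions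
Reagents that add atoms: morpholine C1COCCN1
Why: Proposed new method: the aldehyde of 9 condenses with morpholine to enamine 15, whose β-carbon (C8a) adds to the β-carbon (C4a) of ynal 14 in a Bohlmann–Rahtz-type Michael addition, the alcohol co-solvent relaying the proton so that the 5-aminodienal 16 forms instead of a [2+2] adduct; the triazolylidene then adds to the C6 aldehyde and the Breslow intermediate attacks the C7 ketone (crossed aldehyde–ketone benzoin), joining two carbonyl carbons of like polarity. The closest known reactions are secondary-amine/carbene Michael–benzoin cascades that give cyclopentanones and intramolecular aldehyde–ketone benzoin cyclizations to six-membered ketols; new here are the enamine/ynal pairing in a [3+3] sense and a vinylogous formamide as the acyl-anion precursor, which should be slow but viable because electron-rich aldehydes serve as the acyl donor in crossed benzoins. Ring B closes 6-exo-trig (C6 onto the C7 carbonyl); the C4a–C8a bond closes no ring in this step. C8 epimerizes freely in the β-keto ester, so the benzoin is a dynamic kinetic resolution: the chiral carbene selects the face of the C7 ketone (7R) and the cyclic transition state places the C7 methyl anti to the C8 ester, so hydroxyl and ester end up cis (8R). The step needs 1,4- rather than 1,6-addition to the diynal and attack by C8a rather than by the keto ester carbon C8; the enamine is by far the stronger nucleophile, C4a is the acceptor position next to the formyl group, and only the C6 aldehyde can reach the ketone through a six-membered ring.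

Step 8
Reactants: 17 ring B ketol (morpholine enaminone)
Product: 19 (2S,4S)-4-methylhexan-2-yl (7R,8R)-3-[(E)-3-tert-butoxy-3-oxoprop-1-enyl]-7-hydroxy-7-methyl-6-oxo-7,8-dihydro-6H-isochromene-8-carboxylate, via hydroxymethylene ketol 18 (not isolated)
Conditions: p-TsOH·H2O (1.2 equiv), THF/H2O (10:1), rt; then AgOTf (10 mol %), rt
Reagents that add atoms: water O
Why: Acid hydrolysis of the vinylogous amide frees the hydroxymethylene ketone, whose enol oxygen closes ring A by silver-catalysed 6-endo-dig cycloisomerization onto C3 of the alkyne (the ring closure known for 2-alkynyl carbonyl precursors of isochromenes); attack at C3 is favoured because it is the conjugate position of the ring dienone and gives the fully conjugated pyran.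

Step 9
Reactants: 19 tert-butyl ester of the target
Product: 20 (E)-3-[(7R,8R)-7-hydroxy-7-methyl-8-{[(2S,4S)-4-methylhexan-2-yl]oxycarbonyl}-6-oxo-7,8-dihydro-6H-isochromen-3-yl]prop-2-enoic acid (target)
Conditions: TFA/CH2Cl2 (1:3), 0 °C → rt; evaporation, neutral work-up
Reagents that add atoms: none
Why: Acidolysis of the tert-butyl ester by loss of isobutene should spare the secondary alkyl ester and the tertiary ketol, while the pyran is only protonated reversibly and C8 is not activated in that cation.

Compound list
1 | (S)-1-bromo-2-methylbutane | CC[C@H](C)CBr | starting material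
2 | N-methoxy-N-methylacetamide | CC(=O)N(C)OC | starting material
3 | (S)-2-methylbutylmagnesium bromide | CC[C@H](C)C[Mg]Br | intermediate
4 | (S)-4-methylhexan-2-one | CC[C@H](C)CC(C)=O | intermediate
5 | (2S,4S)-4-methylhexan-2-ol | CC[C@H](C)C[C@H](C)O | intermediate
6 | ethyl 2-acetylpent-4-enoate (racemic) | CCOC(=O)C(CC=C)C(C)=O | starting material
7 | (2S,4S)-4-methylhexan-2-yl 2-acetylpent-4-enoate (both C2 epimers) | CC[C@H](C)C[C@H](C)OC(=O)C(CC=C)C(C)=O | intermediate
8 | (2S,4S)-4-methylhexan-2-yl 2-acetyl-3-(1,2,4-trioxolan-3-yl)propanoate (ozonide) | CC[C@H](C)C[C@H](C)OC(=O)C(CC1OCOO1)C(C)=O | intermediate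
9 | (2S,4S)-4-methylhexan-2-yl 2-acetyl-4-oxobutanoate | CC[C@H](C)C[C@H](C)OC(=O)C(CC=O)C(C)=O | intermediate
10 | hexa-2,4-diyne-1,6-diol | OCC#CC#CCO | starting material
11 | tert-butyl (triphenylphosphoranylidene)acetate | CC(C)(C)OC(=O)C=P(c1ccccc1)(c1ccccc1)c1ccccc1 | starting material
12 | 6-hydroxyhexa-2,4-diynal | OCC#CC#CC=O | intermediate
13 | tert-butyl (E)-8-hydroxyoct-2-en-4,6-diynoate | OCC#CC#C/C=C/C(=O)OC(C)(C)C | intermediate
14 | tert-butyl (E)-8-oxooct-2-en-4,6-diynoate | O=CC#CC#C/C=C/C(=O)OC(C)(C)C | intermediate
15 | (2S,4S)-4-methylhexan-2-yl (E)-2-acetyl-4-(morpholin-4-yl)but-3-enoate (enamine, in equilibrium with its cyclic N,O-acetal) | CC[C@H](C)C[C@H](C)OC(=O)C(/C=C/N1CCOCC1)C(C)=O | intermediate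
16 | (2S,4S)-4-methylhexan-2-yl 2-acetyl-4-[(3E)-5-tert-butoxy-5-oxopent-3-en-1-yn-1-yl]-3-(morpholin-4-ylmethylidene)-6-oxohex-4-enoate (diene geometry mobile) | CC[C@H](C)C[C@H](C)OC(=O)C(C(C)=O)C(=CN1CCOCC1)C(C#C/C=C/C(=O)OC(C)(C)C)=CC=O | intermediate
17 | (2S,4S)-4-methylhexan-2-yl (1R,6R)-6-hydroxy-6-methyl-2-(morpholin-4-ylmethylidene)-5-oxo-3-[(3E)-5-tert-butoxy-5-oxopent-3-en-1-yn-1-yl]cyclohex-3-ene-1-carboxylate | CC[C@H](C)C[C@H](C)OC(=O)[C@@H]1C(=CN2CCOCC2)C(C#C/C=C/C(=O)OC(C)(C)C)=CC(=O)[C@]1(C)O | intermediate
18 | (2S,4S)-4-methylhexan-2-yl (1R,6R)-6-hydroxy-2-(hydroxymethylidene)-6-methyl-5-oxo-3-[(3E)-5-tert-butoxy-5-oxopent-3-en-1-yn-1-yl]cyclohex-3-ene-1-carboxylate | CC[C@H](C)C[C@H](C)OC(=O)[C@@H]1C(=CO)C(C#C/C=C/C(=O)OC(C)(C)C)=CC(=O)[C@]1(C)O | intermediate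
19 | (2S,4S)-4-methylhexan-2-yl (7R,8R)-3-[(E)-3-tert-butoxy-3-oxoprop-1-enyl]-7-hydroxy-7-methyl-6-oxo-7,8-dihydro-6H-isochromene-8-carboxylate | CC[C@H](C)C[C@H](C)OC(=O)[C@@H]1C2=COC(/C=C/C(=O)OC(C)(C)C)=CC2=CC(=O)[C@]1(C)O | intermediate
20 | (E)-3-[(7R,8R)-7-hydroxy-7-methyl-8-{[(2S,4S)-4-methylhexan-2-yl]oxycarbonyl}-6-oxo-7,8-dihydro-6H-isochromen-3-yl]prop-2-enoic acid | CC[C@H](C)C[C@H](C)OC(=O)[C@@H]1C2=COC(/C=C/C(=O)O)=CC2=CC(=O)[C@]1(C)O | target

Total step count: 9. Longest linear sequence: 7 steps (steps 1, 2, 3, 4, 7, 8, 9); steps 5 and 6 build the ynal separately.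

Steps most likely to fail

Step 7 (proposed new method). The carbene may fail to add to the aldehyde of 16, whose carbonyl is strongly deactivated by the vinylogous amine donor, so that no Breslow intermediate forms and 16 drifts instead toward a furan by attack of the keto ester enol on C1. The fallback makes the two bonds in separate, individually known operations. It sets out from 16, obtained by running only the enamine Michael addition of step 7 and isolating the product. Aqueous oxalic acid hydrolyses the enamine to the free hydroxydienal F1. TBSCl and imidazole convert it into the silyl dienol ether F2, whose aldehyde now carries only an alkoxy-type donor comparable to an alkoxybenzaldehyde; its O-silyl regioisomer should interconvert under the basic conditions, and only the isomer with the free C6 aldehyde can cyclize. The appropriate enantiomer of the same triazolium salt with DBU in toluene then effects an ordinary crossed aldehyde–ketone benzoin to the silyl-capped ketol F3. F3 is submitted to the conditions of step 8, where the acid cleaves the silyl enol ether in place of the enamine, so the route is rejoined at 18 and continues to 19.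

Step 8. Oxygen attack on the silver-bound alkyne may go with poor regiocontrol, 5-exo at C4 toward an alkylidene furan competing with 6-endo at C3, or the electron-poor enyne may bind silver too weakly to turn over. The fallback sets out from 17, hydrolysed to 18 as before, and closes ring A by electrophilic iodocyclization (I2, NaHCO3, MeCN, 0 °C), in which the iodonium opens at C3, the carbon better able to carry positive charge, to give the 4-iodopyran F4. Hydrogenolysis of the vinyl iodide with Pd(PPh3)4, HCO2H and Et3N in DMF at 40 °C then returns the route at 19.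

Step 4. The keto aldehyde 9 may be lost by acid-triggered cyclodehydration to the 2-methyl-3-furoate (Paal–Knorr) during ozonide reduction, concentration or storage. The fallback never passes through the free keto aldehyde. It sets out from 5, which is acylated with (E)-4-bromobut-2-enoyl chloride (pyridine, CH2Cl2, 0 °C) to the bromocrotonate F5. Morpholine (2.2 equiv, THF, 0 °C) displaces the allylic bromide to give the morpholinocrotonate F6. LDA (2.1 equiv, THF, −78 °C) forms the amino dienolate, which is acetylated at the α-carbon with N-acetylimidazole (crossed Claisen acylation), and a buffered quench delivers the enamine 15, at which the route is rejoined and carried straight into step 7.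

Further compounds
F1 | step 7 | (2S,4S)-4-methylhexan-2-yl 2-acetyl-3-(hydroxymethylidene)-6-oxo-4-[(3E)-5-tert-butoxy-5-oxopent-3-en-1-yn-1-yl]hex-4-enoate | CC[C@H](C)C[C@H](C)OC(=O)C(C(C)=O)C(=CO)C(C#C/C=C/C(=O)OC(C)(C)C)=CC=O
F2 | step 7 | (2S,4S)-4-methylhexan-2-yl 2-acetyl-3-[(tert-butyldimethylsilyloxy)methylidene]-6-oxo-4-[(3E)-5-tert-butoxy-5-oxopent-3-en-1-yn-1-yl]hex-4-enoate | CC[C@H](C)C[C@H](C)OC(=O)C(C(C)=O)C(=CO[Si](C)(C)C(C)(C)C)C(C#C/C=C/C(=O)OC(C)(C)C)=CC=O
F3 | step 7 | (2S,4S)-4-methylhexan-2-yl (1R,6R)-2-[(tert-butyldimethylsilyloxy)methylidene]-6-hydroxy-6-methyl-5-oxo-3-[(3E)-5-tert-butoxy-5-oxopent-3-en-1-yn-1-yl]cyclohex-3-ene-1-carboxylate | CC[C@H](C)C[C@H](C)OC(=O)[C@@H]1C(=CO[Si](C)(C)C(C)(C)C)C(C#C/C=C/C(=O)OC(C)(C)C)=CC(=O)[C@]1(C)O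
F4 | step 8 | (2S,4S)-4-methylhexan-2-yl (7R,8R)-3-[(E)-3-tert-butoxy-3-oxoprop-1-enyl]-7-hydroxy-4-iodo-7-methyl-6-oxo-7,8-dihydro-6H-isochromene-8-carboxylate | CC[C@H](C)C[C@H](C)OC(=O)[C@@H]1C2=COC(/C=C/C(=O)OC(C)(C)C)=C(I)C2=CC(=O)[C@]1(C)O
F5 | step 4 | (2S,4S)-4-methylhexan-2-yl (E)-4-bromobut-2-enoate | CC[C@H](C)C[C@H](C)OC(=O)/C=C/CBr
F6 | step 4 | (2S,4S)-4-methylhexan-2-yl (E)-4-(morpholin-4-yl)but-2-enoate | CC[C@H](C)C[C@H](C)OC(=O)/C=C/CN1CCOCC1
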